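In a one-step world the capture agent has nothing to touch, yet the runs show that it does. Ash carries more capture agent than elm and ends lower, at 20.2% against 22.0% after 4.0 min.

| flask | substrate | coupling partner | second reagent | third reagent | capture agent | remark | time |
|---|---|---|---|---|---|---|---|
| maple | 0.20 M | 2 equiv | 2.5 equiv | 0.70 equiv | 0.020 M | run made earlier |  |
| elm | 0.20 M | 2 equiv | 2.5 equiv | 0.70 equiv | 0.028 M | run made earlier |  |
| ash | 0.20 M | 2 equiv | 2.5 equiv | 0.70 equiv | 0.044 M | run made earlier |  |
| birch | 0.20 M | 2 equiv | 1.2 equiv | 0.70 equiv | 0.020 M | run made earlier |  |
| east | 0.20 M | 2.00 equiv (fed, over 50 s) | 2.50 equiv | 0.700 equiv | 0.0200 M | all else is in the flask from the start; the feed brings no volume worth counting | 4.0 min |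
| north-east | 0.20 M (fed, over 50 s) | 2.00 equiv | 2.50 equiv | 0.700 equiv | 0.0200 M | all else is in the flask from the start; the feed brings no volume worth counting | 4.0 min |
| west | 0.20 M | 2.00 equiv | 2.50 equiv | 0.700 equiv | 0.0200 M | everything together at the start | 4.0 min |

- maple (time / min: target / %): 0.500: 3.0; 1.00: 6.0; 1.33: 9.6; 2.00: 12.9; 2.50: 16.2
- elm (time / min: target / %): 0.833: 5.4; 1.50: 9.8; 2.50: 15.8; 3.00: 17.9; 4.00: 22.0
- ash (time / min: target / %): 0.833: 5.6; 1.50: 8.9; 2.50: 13.4; 3.00: 16.2; 4.00: 20.2
- birch (time / min: target / %): 0.333: 2.3; 1.00: 6.8; 2.00: 11.6; 3.00: 17.9; 4.00: 22.8

(readings scatter by 0.5 percentage points)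

* which flask leads in amount of target, in percent of the substrate charged ("all alike" within 1.5 percentage points) (east / north-east / west / all alike)
* how much target is there at the end, in percent of the substrate charged: east
* how much target is there at the end, in percent of the substrate charged: north-east
* how much target is there at the end, in percent of the substrate charged: west

- what was read earlier has a scatter of 0.5 percentage points, one standard deviation

I read this as a free stock: something stands ready to become target, and each capture agent removes one unit of it. So I divide the target at 4.0 min by the share of substrate that the capture agent leaves free. This gives the draw fraction f = 0.256, the part of the free stock that has become target by then.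

elm: f = 0.256
ash, as a check: 0.259

The time scales then stack up as follows, fastest first.

- Filling the stock: birch already shows 2.3% at 0.333 min, so I take the stock in birch to be filled within that reading, which is shorter than the feed. Birch's cut in second reagent leaves its 22.8% at 4.0 min close to the west estimate below.
- The feed: 50 s.
- The asked time: 4.0 min.
- Draining the stock: at this pace it takes 15.6 min, longer than the run.

My own reckoning follows, with a fed flask starting late by half its feed:

west: f × free share = 23.0%
either fed flask: 20.6%

So I put west ahead. The forecast differs, with 23% for east, 22.6% for north-east, 23.8% for west and the lead as all alike: “I expect small losses, so the flasks are probably alike”.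

The flasks give 14.8% in east, 19.9% in north-east and 22.8% in west, so west leads.

    substrate + coupling partner → intermediate A (k = 1.50 /M/s)
    second reagent + intermediate A → intermediate B (k = 0.670 /M/s)
    third reagent + intermediate B → target (k = 0.0120 /M/s)
    intermediate B + capture agent → trapped intermediate (k = 0.720 /M/s)
    substrate + intermediate B → side product (k = 0.400 /M/s)

The free stock is intermediate B, the resting state, and east pays a toll in side product. Over the feed, mean [substrate] is 0.0662 M in east against 0.00789 M in north-east, and substrate with intermediate B gives side product, 37.3% in east (each unit counted double). Without that step, the gap between west and east falls from 8 percentage points to 1.3 points. Subtracting the toll from the free share, f gives 13.5% for east.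

The neighbour of east with 10.0 equiv of second reagent holds 42.4% side product, so f gives:

12.2%

The computed result is 13.7%.

The earlier runs and the new flask come from a simulation from invented constants.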